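4 questions stood on one flask in which J takes up the incoming ligand L and gives X, with the leaving ligand G present from the start, and each turns on how much X stands beside the J still unreacted.

all flasks: J 0.10 M; temperature −20 °C

| run | L | G | remark | time |
|---|---|---|---|---|
| autumn | 2 equiv | 5 equiv | the very flask that is asked about, followed so far |  |
| noon | 2 equiv | 10 equiv | run made earlier |  |
| flask | 2.00 equiv | 5.00 equiv |  | 50 min |

| run | time / min | X / % | J / % |
|---|---|---|---|
| autumn | 2.50 | 3.2 | 95.9 |
| autumn | 6.00 | 5.8 | 91.6 |
| autumn | 12.0 | 8.9 | 86.4 |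
| autumn | 30.0 | 12.8 | 70.3 |
| noon | 12.0 | 6.3 | 86.7 |
| noon | 25.0 | 7.2 | 74.8 |
| noon | 40.0 | 5.6 | 62.0 |
| noon | 50.0 | 7.2 | 57.2 |

(scatter of a reading: 1 percentage point)

- what is added takes up no volume worth counting
- steps under discussion: J + L -> G + X; X + L -> G + D; D + L -> G + Z; X <-> E; G + X -> Q
- the earlier runs do not show what temperature does; that part of a forecast is a guess

- amber: at 50 min raise the temperature by 15 K, then wait 1.5 h
- violet: at 50 min take out 90% of the G then present, then wait 1.5 h
- ochre: at 50 min add L, 100% of the amount charged, then wait 1.5 h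
- teal: change nothing and wait 1.5 h more

- X, in percent of the J first charged, at 50 min
- the remedy with the largest gain of X, or "none" below 2 percentage points (amber / violet / ochre / teal / none)
- X present, in percent of the J first charged, after amber
- X present, in percent of the J first charged, after ochre

The autumn run is this flask so far, and the noon run looks nearly the same but had twice the G. J fell alike in both: a first-order constant of 0.0117 min⁻¹ in autumn and a = 0.0112 min⁻¹ at noon (pseudo-first-order, as L changes slowly). X parted, though. At noon it stayed flat within the scatter, with X/J over the last three readings at 0.103, while in autumn it was still climbing at 30.0 min.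

I treated X as a tank filled at aJ and drained at dX, where d is a first-order drain constant. Once X follows the falling J, X/J holds still at the balance ratio ρ = a/(d − a), and the gap to it shrinks with time constant τ = 1/(d − a). The noon reading gives d = 0.120 min⁻¹. I assumed that d goes with G, as in G + X → Q, so this flask has d = 0.0598 min⁻¹, ρ = 0.230 and τ = 20.6 min. So the two runs end apart: the stronger noon drain brought a lower ratio, approached with a time constant τ of 9.19 min at noon.

As a check from different readings, this gives 12.6% for the autumn reading of 12.8%. For 50 min I committed to 12.0%. Waiting would bring X down with J to about 4.81%, whereas taking out G puts d at 0.00598 min⁻¹, below a, so X piles up.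

The forecast said 12%, violet, 1% after amber and 4.5% after ochre, on the ground that “Removing G cuts the drain”.

The flask gave 12.0% and violet, a gain of 13 percentage points, with 0.247% after amber and 4.49% after ochre.

    J + L → G + X (k = 0.00110 M⁻¹ s⁻¹, Ea = 60.0 kJ mol⁻¹)
    X + L → G + D (k = 5.80 × 10⁻⁵ M⁻¹ s⁻¹, Ea = 56.0 kJ mol⁻¹)
    D + L → G + Z (k = 5.20 × 10⁻⁴ M⁻¹ s⁻¹, Ea = 48.0 kJ mol⁻¹)
    X ⇌ E (K = 12.0, k = 2.30 × 10⁻⁵ s⁻¹, Ea = 85.0 kJ mol⁻¹, ΔH = −36.0 kJ mol⁻¹)
    G + X → Q (k = 0.00180 M⁻¹ s⁻¹, Ea = 66.0 kJ mol⁻¹)
    (constants at −20 °C)

At 19.9 min X went into Q 89 times as fast as into D. Its half-life by the step to D, 17 h, was long against 50 min. In this flask X/J at 50.0 min stood at 0.214, against 0.210 from ρ and τ. The forecast's 12% would have been wrong for the neighbour charged with 3.00 equiv of G, where ρ = 0.452 gives 18.4% and that flask held 17.9%.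

Readings and results are calculated for substances that don't exist; scatter was added.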